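The earlier runs and the new flask come from a simulation for substances that don't exist; the scatter is artificial.

My next run hung on amounts: 0.25 M of substrate was to meet a liquid that saturates at 15 mM of dissolved gas. I had to choose between feeding it over 30 h (elm) and adding it all at the start (larch).

| flask | substrate | gas phase | temperature | remark | time |
|---|---|---|---|---|---|
| blue | 0.35 M (fed, over 30 h) | 15 mM (held) | 45 °C | run made earlier |  |
| green | 0.55 M (fed, over 30 h) | 15 mM (held) | 60 °C | run made earlier |  |
| elm | 0.25 M (fed, over 30 h) | 15 mM (held) | 60 °C |  | 30 h |
| larch | 0.25 M | 15 mM | 60 °C | everything together at the start | 30 h |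

- blue (time / h: target / %, side product / %): 12.0: 15, 17; 25.0: 39, 39; 40.0: 50, 49; 48.0: 53, 49; 60.0: 51, 49; 96.0: 53, 50
- green (time / h: target / %, side product / %): 3.00: 4, 7; 5.00: 5, 14; 8.00: 7, 18; 12.0: 11, 27; 20.0: 20, 46; 40.0: 32, 65

(standard deviation of a reading: 1.5 percentage points)

1. which of the two ends with the higher share of target in all that became target or side product ("neither" if they lie within 2 percentage points) (elm / larch / neither)
2. share of target in all that became target or side product, elm
3. share of target in all that became target or side product, larch

- percentages count the whole charge, also what has not yet gone in

1. I assumed that each target takes up one dissolved gas and that the liquid starts saturated.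

2. The green run had made 20% of target from its 0.55 M by 20.0 h. I read that as an average gas inflow in green of 5.50 mM h⁻¹, a rough reading that also counts the gas the liquid held at the start.

3. At 12.0 h, green had received 40.0% of its charge and showed 38.0% as products, so it held about 2.00%. Freezing that holding, I multiplied it by the dosing time and got a substrate lifetime of 0.600 h. This is a rough reading, since each product carries a scatter of 1.5 percentage points.

4. I carried one quantity forward, the gas allowance: the saturated liquid's gas plus the inflow while substrate is present, as a share of the charge. For larch, with substrate present for about one lifetime as read in green, it is 7.32%. For elm, with substrate arriving over the whole dosing time, it is 72.0%.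

5. Green's last reading gave a target share, or selectivity, of 33.0%. Elm's allowance is larger than that, so I put no gas cap on elm and expected about green's share there, although green's charge was larger. Larch's allowance is smaller, so I expected larch to stop near its allowance, and I chose to feed.

The forecast said neither, with elm at 31% (26% to 36%) and larch at 33% (22% to 48%), noting that “No run tests high substrate levels”.

Elm ended at 36.4% and larch at 7.77%, so elm gave the higher share. By 15.0 h, larch already held 0% substrate and 7.77% target. Larch's allowance of 7.32% lies 0.45 points below larch's result.

    gas phase ⇌ dissolved gas, rate k1*(csat - [dissolved gas]) (kL = 1.18 h⁻¹)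
    substrate + dissolved gas → target (k = 94.4 L mol⁻¹ h⁻¹, Ea = 72.0 kJ mol⁻¹)
    substrate → side product (k = 1.86 h⁻¹, Ea = 112 kJ mol⁻¹)
    2 dissolved gas → homo dimer (k = 4.32 L mol⁻¹ h⁻¹, Ea = 68.0 kJ mol⁻¹)
    (constants at 60 °C)

A neighbour flask like elm, but charged with 1.0 M of substrate, has an allowance of 18.0%, below green's share. The computed share there is 26.5%, which is 8.5 points above the allowance, with target forming at 8.71 mM h⁻¹ on average against my 5.50 mM h⁻¹.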